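## Retrosynthetic overview

1. Target 19 comes from acetylation of allylic alcohol 18. The CH(O)–CH2 bond of 18 comes from a catalytic asymmetric addition of side-chain dialkylzinc 17 to the 2-substituted acrolein 8, which sets the carbinol centre.
2. Enal 8 comes from allyl enone 6 by linear hydroformylation and then α-methylenation (allyl → CH2CH2C(=CH2)CHO).
3. Enone 6 comes from the prochiral dienone 4 by a desymmetrising CuH 1,4-reduction, which sets both ring stereocentres in one step.
4. Key bond, ring C4–CH2: dienone 4 comes from 3,4,5-trimethylphenol 1 and allylsilane 2. The phenol para carbon is made electrophilic (a phenoxenium ion, that is, a doubly vinylogous enolonium equivalent), so two natural nucleophiles are joined and the quaternary carbon is formed.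
5. Neither ring is built by cyclisation. The carbocycle is the dearomatised ring of 1 (step 1). The butenolide arrives intact from 13 by B-alkyl Suzuki coupling (step 6). Side chain 16 comes from 9, 10 and 13.

Assumption: the absolute sense of the two catalyst-controlled steps (2 and 8) is assigned by analogy with simple enones and enals. Both antipodes of each ligand are sold, so a reversed sense only means using the other antipode. 4-Bromofuran-2(5H)-one 13 is taken as a catalogue compound.

## Route

Step 1
Reactants: 1 3,4,5-trimethylphenol; 2 allyltrimethylsilane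
Product: 4 4-allyl-3,4,5-trimethylcyclohexa-2,5-dien-1-one, via 3,4,5-trimethylphenoxenium cation 3 (not isolated)
Conditions: PhI(OAc)2 (1.2 equiv), 2 (4 equiv), (CF3)2CHOH, 0 °C, 15 min
Reagents that add atoms: none
Why: Oxidative (polarity-reversed) Hosomi–Sakurai allylation: PhI(OAc)2 in cation-stabilising, non-nucleophilic HFIP converts the phenol into phenoxenium ion 3, whose para carbon (normally a nucleophile) is attacked by the γ-carbon of the allylsilane (also a nucleophile), and loss of Me3Si+ gives the quaternary carbon; the product is achiral, so no stereocentre is set yet.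

Step 2
Reactants: 4 4-allyl-3,4,5-trimethylcyclohexa-2,5-dien-1-one
Product: 6 (4R,5R)-4-allyl-3,4,5-trimethylcyclohex-2-en-1-one, via diethoxymethylsilyl dienol ether 5 (not isolated)
Conditions: Cu(OAc)2·H2O (3 mol %), (S)-DTBM-SEGPHOS (3.3 mol %), (EtO)2MeSiH (1.1 equiv), toluene, −25 °C; then 1 M HCl, THF, 0 °C
Reagents that add atoms: none
Why: Proposed new method: asymmetric CuH conjugate reduction of β,β-disubstituted cyclic enones is the closest known reaction type (desymmetrising conjugate hydrosilylation of 4,4-disubstituted cyclohexadienones is known with Rh) and is extended here to a 3,5-dimethyl dienone, where L*CuH delivers hydride to one of the two enantiotopic β-carbons from the ring face bearing the small C4-methyl (anti to allyl), so catalyst control (which arm) and substrate control (which face) reinforce each other and fix C4 (R) and C5 (R, 5-Me cis to allyl) together, while σ-bond metathesis with the silane holds the product as 2-silyloxydiene 5, which is no longer an acceptor and cannot be over-reduced.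

Step 3
Reactants: 6 (4R,5R)-4-allyl-3,4,5-trimethylcyclohex-2-en-1-one
Product: 7 4-[(1R,6R)-1,2,6-trimethyl-4-oxocyclohex-2-en-1-yl]butanal
Conditions: Rh(acac)(CO)2 (0.5 mol %), BIPHEPHOS (1.5 mol %), CO/H2 1:1 (10 bar), toluene, 60 °C
Reagents that add atoms: carbon monoxide [C-]#[O+]
Why: Linear-selective Rh-catalysed hydroformylation: the wide-bite-angle bisphosphite and the neighbouring quaternary carbon direct the formyl group to the terminal carbon, the trisubstituted conjugated C=C is inert, and no stereocentre is created or touched.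

Step 4
Reactants: 7 4-[(1R,6R)-1,2,6-trimethyl-4-oxocyclohex-2-en-1-yl]butanal
Product: 8 2-methylidene-4-[(1R,6R)-1,2,6-trimethyl-4-oxocyclohex-2-en-1-yl]butanal
Conditions: 37 % aq. CH2O (1.2 equiv), pyrrolidine (10 mol %), EtCO2H (10 mol %), i-PrOH, 45 °C
Reagents that add atoms: formaldehyde C=O
Why: Organocatalytic Mannich-type α-methylenation (aldehyde enamine plus formaldehyde iminium, then β-elimination of the amine) occurs only at the sole α-CH2 of the aldehyde, which forms its enamine far faster than the hindered enone, and no stereocentre is involved.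

Step 5
Reactants: 9 but-3-yn-1-ol; 10 vinyl bromide
Product: 12 (3E)-3-methylhexa-3,5-dien-1-ol, via alkenylalane 11 (not isolated)
Conditions: AlMe3 (3 equiv), Cp2ZrCl2 (0.25 equiv), CH2Cl2, 0 °C → rt; then 10 (1 M in THF, 2 equiv), Pd(PPh3)4 (5 mol %), ZnCl2 (cat.), rt; aq. work-up
Reagents that add atoms: trimethylaluminium C[Al](C)C
Why: Negishi Zr-catalysed carboalumination adds Me–Al syn with Me on the internal carbon, which fixes the E trisubstituted alkene, and the Pd/Zn co-catalysed Negishi alkenyl–alkenyl coupling with vinyl bromide proceeds with retention of that geometry.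

Step 6
Reactants: 12 (3E)-3-methylhexa-3,5-dien-1-ol; 13 4-bromofuran-2(5H)-one
Product: 15 4-[(3E)-6-hydroxy-4-methylhex-3-en-1-yl]furan-2(5H)-one, via bis-9-BBN adduct 14 (not isolated)
Conditions: 9-BBN-H (2.2 equiv), THF, 0 °C → rt; then 13, PdCl2(dppf) (5 mol %), AsPh3 (5 mol %), 3 M aq. K3PO4, DMF, rt
Reagents that add atoms: none
Why: 9-BBN (one equivalent is consumed by the OH) hydroborates only the monosubstituted terminus of the diene to give the primary homoallylic borane, which undergoes B-alkyl Suzuki–Miyaura coupling with the β-bromobutenolide; the E alkene is untouched.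

Step 7
Reactants: 15 4-[(3E)-6-hydroxy-4-methylhex-3-en-1-yl]furan-2(5H)-one
Product: 16 4-[(3E)-6-iodo-4-methylhex-3-en-1-yl]furan-2(5H)-one
Conditions: PPh3, I2, imidazole, CH2Cl2, 0 °C
Reagents that add atoms: iodine II
Why: Appel iodination of a primary alcohol (SN2 on the alkoxyphosphonium salt) is neutral and leaves the butenolide and the alkene geometry intact.

Step 8
Reactants: 16 4-[(3E)-6-iodo-4-methylhex-3-en-1-yl]furan-2(5H)-one; 8 2-methylidene-4-[(1R,6R)-1,2,6-trimethyl-4-oxocyclohex-2-en-1-yl]butanal
Product: 18 4-[(3E,7R)-7-hydroxy-4-methyl-8-methylidene-10-[(1R,6R)-1,2,6-trimethyl-4-oxocyclohex-2-en-1-yl]dec-3-en-1-yl]furan-2(5H)-one, via dialkylzinc 17 (not isolated)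
Conditions: 16 (2.5 equiv), Et2Zn (neat), CuI (0.3 mol %), 50 °C, then 0.1 mbar; (1S,2S)-C6H10(NHTf)2 (8 mol %), Ti(OiPr)4 (1.2 equiv), toluene, −20 °C, then 8 (1 equiv); 1 M HCl
Reagents that add atoms: none
Why: Iodine–zinc exchange followed by Ti–bis(sulfonamide)-catalysed enantioselective dialkylzinc 1,2-addition to an α-branched enal (the best substrate class for this catalyst), in which the (S,S)-ligand directs the alkyl group to the aldehyde face that gives the (R)-carbinol under pure catalyst control (the ring centres are remote), while the enone and lactone carbonyls are inert to R2Zn/Ti(OiPr)4 at −20 °C.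

Step 9
Reactants: 18 4-[(3E,7R)-7-hydroxy-4-methyl-8-methylidene-10-[(1R,6R)-1,2,6-trimethyl-4-oxocyclohex-2-en-1-yl]dec-3-en-1-yl]furan-2(5H)-one
Product: 19 (4R,7E)-7-methyl-3-methylidene-10-(5-oxo-2,5-dihydrofuran-3-yl)-1-[(1R,6R)-1,2,6-trimethyl-4-oxocyclohex-2-en-1-yl]dec-7-en-4-yl acetate (target)
Conditions: Ac2O (1.5 equiv), pyridine, DMAP (5 mol %), CH2Cl2, 0 °C → rt
Reagents that add atoms: acetic anhydride CC(=O)OC(C)=O
Why: DMAP-catalysed O-acylation does not break the C–O bond, so the (R)-centre is retained, and no other group reacts.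

## Compound list

1 | 3,4,5-trimethylphenol | Cc1cc(O)cc(C)c1C | starting material
2 | allyltrimethylsilane | C=CC[Si](C)(C)C | starting material
3 | 3,4,5-trimethylphenoxenium cation (positive charge drawn at C4) | CC1=CC(=O)C=C(C)[C+]1C | intermediate
4 | 4-allyl-3,4,5-trimethylcyclohexa-2,5-dien-1-one (achiral) | C=CCC1(C)C(C)=CC(=O)C=C1C | intermediate
5 | {[(3R,4R)-4-allyl-3,4,5-trimethylcyclohexa-1,5-dien-1-yl]oxy}diethoxy(methyl)silane | C=CC[C@@]1(C)C(C)=CC(O[Si](C)(OCC)OCC)=C[C@H]1C | intermediate
6 | (4R,5R)-4-allyl-3,4,5-trimethylcyclohex-2-en-1-one (5-Me cis to allyl, trans to 4-Me) | C=CC[C@@]1(C)C(C)=CC(=O)C[C@H]1C | intermediate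
7 | 4-[(1R,6R)-1,2,6-trimethyl-4-oxocyclohex-2-en-1-yl]butanal | O=CCCC[C@@]1(C)C(C)=CC(=O)C[C@H]1C | intermediate
8 | 2-methylidene-4-[(1R,6R)-1,2,6-trimethyl-4-oxocyclohex-2-en-1-yl]butanal | C=C(C=O)CC[C@@]1(C)C(C)=CC(=O)C[C@H]1C | intermediate
9 | but-3-yn-1-ol | C#CCCO | starting material
10 | vinyl bromide | C=CBr | starting material
11 | (E)-alkenylalane, O-dimethylaluminium alkoxide of (E)-4-(dimethylalumanyl)-3-methylbut-3-en-1-ol | C[Al](C)OCC/C(C)=C/[Al](C)C | intermediate
12 | (3E)-3-methylhexa-3,5-dien-1-ol | OCC/C(C)=C/C=C | intermediate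
13 | 4-bromofuran-2(5H)-one | O=C1C=C(Br)CO1 | starting material
14 | bis-9-BBN adduct: (3E)-6-(9-BBN)-3-methylhex-3-en-1-yl 9-BBN borinate | B1(CC/C=C(\C)CCOB2C3CCCC2CCC3)C2CCCC1CCC2 | intermediate
15 | 4-[(3E)-6-hydroxy-4-methylhex-3-en-1-yl]furan-2(5H)-one | OCC/C(C)=C/CCC1=CC(=O)OC1 | intermediate
16 | 4-[(3E)-6-iodo-4-methylhex-3-en-1-yl]furan-2(5H)-one | ICC/C(C)=C/CCC1=CC(=O)OC1 | intermediate
17 | bis[(3E)-3-methyl-6-(5-oxo-2,5-dihydrofuran-3-yl)hex-3-en-1-yl]zinc | O=C1C=C(CC/C=C(\C)CC[Zn]CC/C(C)=C/CCC2=CC(=O)OC2)CO1 | intermediate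
18 | 4-[(3E,7R)-7-hydroxy-4-methyl-8-methylidene-10-[(1R,6R)-1,2,6-trimethyl-4-oxocyclohex-2-en-1-yl]dec-3-en-1-yl]furan-2(5H)-one | C=C(CC[C@@]1(C)C(C)=CC(=O)C[C@H]1C)[C@@H](CC/C(C)=C/CCC1=CC(=O)OC1)O | intermediate
19 | (4R,7E)-7-methyl-3-methylidene-10-(5-oxo-2,5-dihydrofuran-3-yl)-1-[(1R,6R)-1,2,6-trimethyl-4-oxocyclohex-2-en-1-yl]dec-7-en-4-yl acetate | C=C(CC[C@@]1(C)C(C)=CC(=O)C[C@H]1C)[C@@H](CC/C(C)=C/CCC1=CC(=O)OC1)OC(C)=O | target

## Step count and risks

Total step count: 9.
Longest linear sequence: 6 steps (1 → 2 → 3 → 4 → 8 → 9). The side-chain branch is 5 → 6 → 7 and joins at step 8.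

**Step 1 (most likely to fail).** The para carbon is flanked by two methyl groups. Competing pathways are ortho attack with rearomatisation, loss of H+ from the 4-methyl to give a quinone methide, and capture of the cation by acetate or solvent.

The fallback separates the oxidation from the C–C bond formation while keeping the same polarity. It sets out from 1, which is oxidised with PhI(OAc)2 in methanol to the isolable phenoxenium precursor 4-methoxy-3,4,5-trimethylcyclohexa-2,5-dien-1-one F1. This p-quinol ether is then ionised with catalytic TMSOTf in CH2Cl2 at −78 °C in the presence of 2. No oxidant, acetate or protic solvent is then present to compete. The product is 4, where the route is rejoined.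

**Step 2.** The β-carbon lies next to a quaternary centre, so the reduction may be slow. The facial bias rests only on methyl versus allyl, so ee and dr may be modest.

The fallback replaces enantiotopic-alkene selection by enantiotopic-proton selection.
- It sets out from 4, which is reduced on both arms with an achiral CuH (Stryker-type reagent, excess silane, t-BuOH).
- Both hydrides add anti to the allyl group and give meso-(3S,4s,5R)-4-allyl-3,4,5-trimethylcyclohexan-1-one F2.
- A chiral lithium bis(1-phenylethyl)amide with in-situ TMSCl at −100 °C removes one of the two enantiotopic α-protons and gives {[(3S,4R,5R)-4-allyl-3,4,5-trimethylcyclohex-1-en-1-yl]oxy}trimethylsilane F3.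
- Saegusa–Ito oxidation (Pd(OAc)2, MeCN) restores the C2=C3 double bond, erasing the C3 centre, and returns to the route at 6.

**Step 8.** The iodine–zinc exchange has to tolerate the butenolide, and the homoallyl radical formed in the exchange could scramble the alkene. The excess of side chain and the ee are further concerns.

The fallback moves stereocontrol from the C–C bond formation to a kinetic resolution.
- It sets out from 16 and 8, which are joined by a Takai-type alkyl Nozaki–Hiyama coupling (CrCl2, catalytic cobalt phthalocyanine, DMF, rt).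
- This gives 18 mixed about 1:1 with its carbinol epimer 4-[(3E,7S)-7-hydroxy-4-methyl-8-methylidene-10-[(1R,6R)-1,2,6-trimethyl-4-oxocyclohex-2-en-1-yl]dec-3-en-1-yl]furan-2(5H)-one F4.
- Sharpless kinetic resolution follows (Ti(OiPr)4, L-(+)-DIPT, t-BuOOH, 4 Å MS, −20 °C, about 55 % conversion). 2-Substituted 1-alken-3-ols are among the best substrates for it.
- Only the (S)-carbinol is epoxidised, giving the epoxy alcohol 4-[(3E,7S)-7-hydroxy-4-methyl-7-[(2R)-2-{2-[(1R,6R)-1,2,6-trimethyl-4-oxocyclohex-2-en-1-yl]ethyl}oxiran-2-yl]hept-3-en-1-yl]furan-2(5H)-one F5.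
- F5 is removed by chromatography, and the unreacted alcohol is 18, where the route is rejoined.

## Further compounds

F1 | step 1 | 4-methoxy-3,4,5-trimethylcyclohexa-2,5-dien-1-one | COC1(C)C(C)=CC(=O)C=C1C
F2 | step 2 | meso-(3S,4s,5R)-4-allyl-3,4,5-trimethylcyclohexan-1-one (3-Me, 5-Me and allyl all cis) | C=CC[C@@]1(C)[C@@H](C)CC(=O)C[C@H]1C
F3 | step 2 | {[(3S,4R,5R)-4-allyl-3,4,5-trimethylcyclohex-1-en-1-yl]oxy}trimethylsilane | C=CC[C@@]1(C)[C@@H](C)C=C(O[Si](C)(C)C)C[C@H]1C
F4 | step 8 | 4-[(3E,7S)-7-hydroxy-4-methyl-8-methylidene-10-[(1R,6R)-1,2,6-trimethyl-4-oxocyclohex-2-en-1-yl]dec-3-en-1-yl]furan-2(5H)-one | C=C(CC[C@@]1(C)C(C)=CC(=O)C[C@H]1C)[C@H](CC/C(C)=C/CCC1=CC(=O)OC1)O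
F5 | step 8 | 4-[(3E,7S)-7-hydroxy-4-methyl-7-[(2R)-2-{2-[(1R,6R)-1,2,6-trimethyl-4-oxocyclohex-2-en-1-yl]ethyl}oxiran-2-yl]hept-3-en-1-yl]furan-2(5H)-one | O[C@@H](CC/C(C)=C/CCC1=CC(=O)OC1)[C@@]1(CC[C@@]2(C)C(C)=CC(=O)C[C@H]2C)CO1
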